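**Retrosynthetic overview**
1. Target ⇒ its tetramethyl ether. Global O-demethylation is the last step, and the formyl group is carried unprotected from the first starting material.
2. Tetramethyl ether ⇒ (2,6-dimethoxy-4-formylphenyl)(4-anisyl)alkyne + 1-iodo-3,5-dimethoxybenzene. A new gold-catalysed demethylative oxyarylation forms the O1–C2 and C3–aryl bonds in one operation.
3. Alkyne ⇒ 4-bromo-3,5-dimethoxybenzaldehyde + 4-ethynylanisole (Sonogashira). The two methoxy groups flanking the alkyne are equivalent, so the 4-oxy/6-formyl pattern is fixed by symmetry.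
4. Ring order: the three benzene rings are bought. The furan ring is the only ring formed (step 2).

Assumption: the SMILES carries no stereodescriptor and the molecule has no stereocentre and no stable chiral axis (both pendant aryl rings are symmetric about their bond axes). It is therefore achiral, and "single enantiomer" means the compound itself.

**Step 1**
Reactants: 1 aryl bromide 4-bromo-3,5-dimethoxybenzaldehyde; 2 alkyne 1-ethynyl-4-methoxybenzene (4-ethynylanisole)
Product: 3 diarylalkyne 3,5-dimethoxy-4-[(4-methoxyphenyl)ethynyl]benzaldehyde
Conditions: PdCl2(MeCN)2 (2 mol%), XPhos (6 mol%), Cs2CO3 (2 equiv), MeCN, 80 °C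
Reagents that add atoms: none
Why: Copper-free Sonogashira coupling: the para-formyl group accelerates oxidative addition of zerovalent palladium into the C–Br bond, the bulky biarylphosphine XPhos tolerates the two ortho methoxy groups, the non-enolisable aldehyde is inert to Cs2CO3, and the methyl ethers keep the alkyne from cyclising early; no stereocentre is formed.

**Step 2**
Reactants: 3 diarylalkyne 3,5-dimethoxy-4-[(4-methoxyphenyl)ethynyl]benzaldehyde; 4 aryl iodide 1-iodo-3,5-dimethoxybenzene
Product: 5 tetramethyl ether 3-(3,5-dimethoxyphenyl)-4-methoxy-2-(4-methoxyphenyl)-1-benzofuran-6-carbaldehyde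
Conditions: (MeDalphos)AuCl [MeDalphos = (1-adamantyl)2P(C6H4-2-NMe2)] (5 mol%), AgOTf (1.2 equiv), 4 Å MS, ClCH2CH2Cl, 80 °C
Reagents that add atoms: none
Why: Proposed new method: demethylative oxyarylation of a 2-alkynylanisole with an aryl iodide under monovalent/trivalent gold redox catalysis; the P,N-ligated gold cation adds oxidatively to the electron-rich iodide 4, AgOTf strips the iodide, the cationic aryl complex of trivalent gold binds the push-pull alkyne of 3, one of the two equivalent ortho-methoxy oxygens attacks anti at the anisyl-bearing carbon (5-endo-dig, positive charge stabilised by the anisyl ring), triflate takes the methyl group off the oxonium oxygen, and fast cis aryl–vinyl reductive elimination from trivalent gold forms the C3–aryl bond and returns monovalent gold; because a methyl cation and not a proton is released, protodeauration to the 3-H benzofuran cannot compete; the closest known reaction types are gold-catalysed oxyarylation of alkenes with aryl iodides using the same hemilabile ligand, arylative cyclisation of free 2-alkynylphenols (Cacchi type with palladium, or gold with arenediazonium salts) and Larock iodocyclisation of 2-alkynylanisoles, none of which uses an aryl methyl ether as the oxygen nucleophile together with an aryl iodide; no stereocentre is formed.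

**Step 3**
Reactants: 5 tetramethyl ether 3-(3,5-dimethoxyphenyl)-4-methoxy-2-(4-methoxyphenyl)-1-benzofuran-6-carbaldehyde
Product: 6 target 3-(3,5-dihydroxyphenyl)-4-hydroxy-2-(4-hydroxyphenyl)-1-benzofuran-6-carbaldehyde
Conditions: BBr3 (10 equiv), CH2Cl2, −78 °C to rt; then H2O, 0 °C
Reagents that add atoms: none
Why: Lewis acid-mediated aryl methyl ether cleavage (BBr3 demethylation): boron binds each ether oxygen and bromide removes the methyl group by SN2 attack, the aromatic benzofuran core is inert, and aqueous work-up frees the four phenols and the aldehyde; no stereocentre is involved.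

**Compound list**
1 | 4-bromo-3,5-dimethoxybenzaldehyde (achiral) | COc1cc(C=O)cc(OC)c1Br | starting material
2 | 1-ethynyl-4-methoxybenzene (achiral) | C#Cc1ccc(OC)cc1 | starting material
3 | 3,5-dimethoxy-4-[(4-methoxyphenyl)ethynyl]benzaldehyde (achiral) | COc1ccc(cc1)C#Cc1c(OC)cc(C=O)cc1OC | intermediate
4 | 1-iodo-3,5-dimethoxybenzene (achiral) | COc1cc(I)cc(OC)c1 | starting material
5 | 3-(3,5-dimethoxyphenyl)-4-methoxy-2-(4-methoxyphenyl)-1-benzofuran-6-carbaldehyde (achiral) | O=Cc1cc(OC)c2c(-c3cc(OC)cc(OC)c3)c(-c3ccc(OC)cc3)oc2c1 | intermediate
6 | 3-(3,5-dihydroxyphenyl)-4-hydroxy-2-(4-hydroxyphenyl)-1-benzofuran-6-carbaldehyde (CNP0078653.0, achiral) | O=Cc1cc(O)c2c(-c3cc(O)cc(O)c3)c(-c3ccc(O)cc3)oc2c1 | target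

Total step count: 3. Longest linear sequence: 3 steps (1 → 3 → 5 → 6).

**Steps most likely to fail**

**Step 2 (the proposed new step).**
- An aryl methyl ether is a much weaker nucleophile than a phenoxide.
- The bulky complex of trivalent gold must sit at C3 next to the remaining C4 methoxy group.
- Iodide 4 can itself be C–H arylated by the aryl gold species.
- The methylating by-product may alkylate the ligand nitrogen.

The fallback uses known chemistry only. It sets out from 3 and comes back at 5. Larock iodocyclisation of 3 with I2 in CH2Cl2 at room temperature closes the furan ring with loss of one methyl group. It gives 3-iodo-4-methoxy-2-(4-methoxyphenyl)-1-benzofuran-6-carbaldehyde F1. Suzuki–Miyaura coupling of F1 with commercial 3,5-dimethoxyphenylboronic acid (Pd(OAc)2, SPhos, K3PO4, toluene/H2O, 90 °C) then gives 5.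

**Step 3.**
- The BBr3-activated aldehyde can be attacked by the electron-rich resorcinol rings, giving Friedel–Crafts oligomers.
- The aldehyde can be converted into a benzal bromide.
- The hindered C4 ether may be cleaved slowly.

The fallback removes the electrophilic formyl group during the Lewis acid step. It sets out from 5 and comes back at 6. Oxidative conversion of the aldehyde with I2 and aqueous NH3 in THF at room temperature gives 3-(3,5-dimethoxyphenyl)-4-methoxy-2-(4-methoxyphenyl)-1-benzofuran-6-carbonitrile F2. BBr3 in CH2Cl2 then gives 3-(3,5-dihydroxyphenyl)-4-hydroxy-2-(4-hydroxyphenyl)-1-benzofuran-6-carbonitrile F3. DIBAL-H (7 equiv, THF, −78 to 0 °C) followed by 1 M HCl reduces the nitrile of F3 to the aldehyde 6.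

**Step 1.**
- The doubly ortho-substituted aryl palladium bromide may take up the acetylide slowly.
- The alkyne then oligomerises under basic conditions.

The fallback replaces in situ deprotonation with a preformed, neutral tin acetylide. It sets out from 2 and comes back at 3. Heating 2 neat with Bu3SnOMe at 70 °C, with removal of the volatile by-product in vacuo, gives tributyl[(4-methoxyphenyl)ethynyl]stannane F4. Base-free Stille coupling of F4 with 1 (Pd(P(t-Bu)3)2, toluene, 100 °C) gives 3.

**Further compounds**
F1 | step 2 | 3-iodo-4-methoxy-2-(4-methoxyphenyl)-1-benzofuran-6-carbaldehyde | O=Cc1cc(OC)c2c(I)c(-c3ccc(OC)cc3)oc2c1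
F2 | step 3 | 3-(3,5-dimethoxyphenyl)-4-methoxy-2-(4-methoxyphenyl)-1-benzofuran-6-carbonitrile | N#Cc1cc(OC)c2c(-c3cc(OC)cc(OC)c3)c(-c3ccc(OC)cc3)oc2c1
F3 | step 3 | 3-(3,5-dihydroxyphenyl)-4-hydroxy-2-(4-hydroxyphenyl)-1-benzofuran-6-carbonitrile | N#Cc1cc(O)c2c(-c3cc(O)cc(O)c3)c(-c3ccc(O)cc3)oc2c1
F4 | step 1 | tributyl[(4-methoxyphenyl)ethynyl]stannane | CCCC[Sn](CCCC)(CCCC)C#Cc1ccc(OC)cc1
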